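**Numbering.** Compounds carry the numbers of the steps and of the compound list below. Ring positions use eremophilane numbering: ring A = C1, C2, C3, C4, C5, C10; ring B = C5, C6, C7, C8, C9, C10; C15 is the methyl on C4, C14 the methyl on C5, C11 the isopropylidene carbon on C7.

## Analysis of the target

The target 22 is a 3-acyloxy-eremophila-1,9,7(11)-trien-8-one: a decalin core whose C3 oxygen carries a (2E,4E,6S)-6-methylocta-2,4-dienoyl group. The core holds three contiguous stereocentres, C3 (S), C4 (R) and the quaternary C5 (R), with the C3 oxygen, the C4 methyl and the C5 methyl all on one face of ring A; the fourth stereocentre, C6′ (S) of the acyl chain, is remote and is best bought. Every other ring carbon except C6 is sp2: C1=C2, C9=C10, the C8 ketone and C7=C11 form a cross-conjugated trienone. The feature that decides the strategy lies in ring A: C10 is an sp2 ring-fusion carbon whose double bond to C9 is exocyclic to ring A and stands next to the ring A alkene C1=C2. This is exactly the pattern left behind when a vinylallene C3=C2–C1=C10=C9 adds an alkene C4=C5 across C3 and C10. Sensitive groups are the C3 ester (allylic, at the far end of the dienone, prone to ionisation and elimination), the dienone (γ- and ε-deprotonation, conjugate addition) and the dienoate (E/Z drift, deconjugation). The difficulty is the all-cis triad with a quaternary carbon in a ring that has almost no sp3 positions to relay stereocontrol, together with an oxidation pattern that a stepwise annulation reaches only through several late adjustments.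

## Retrosynthetic reasoning

**Ester bond C3–O–C1′ (22 ⇒ 20 + 5).** The acyl chain is cut off last. This keeps the isomerisation-prone dienoate out of every earlier step, makes the route convergent, and leaves the C3–O bond untouched, so the C3 configuration is carried over with retention. Acid 5 goes back through ester 4 to aldehyde 3 and phosphonate 2 (vinylogous olefination at C4′=C5′), and 3 to the commercial alcohol 1, which supplies C6′.

**Silyl ether (20 ⇒ 19).** The C3 oxygen travels through the key step as a bulky silyl enol ether oxygen, which survives base and heat and is removed under buffered fluoride.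

**Bonds C3–C4 and C5–C10 (19 ⇒ 18).** Both rings are opened at once by a retro-[4+2]: ring A is the cycloaddition ring, ring B the tether ring. The cut is made here because the product pattern C9=C10 (exocyclic to ring A) plus C1=C2 is the signature of a vinylallene diene, so the complete trienone arrives at the right oxidation level with no redox step afterwards. The precursor 18 is an open chain with no stereocentre, only an allene axis and two (E) double bonds. The forward reaction has to add the unactivated trisubstituted alkene C4=C5 to the diene C10=C1–C2=C3, form the quaternary C5, and translate the axis and the two alkene geometries into C3, C4 and C5.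

**Proton shift C9–H to C1–H (18 ⇒ 17).** The allene is not carried as such. It is unmasked from the achiral skipped ynone 17 by a 1,3-prototropic shift, and this is where the absolute configuration is introduced, as the axis. The forward step must protonate C1 on one face and hand the allene on to the cycloaddition before it can racemise.

**Bond C9–C10 (17 ⇒ 8 + 16).** The ynone is cut between the methylene carbon and the alkyne into enyne 8 (C10, C1, C2, C3) and diazoketone 16 (C4 to C9 with C11 to C15). The forward reaction is a copper-catalysed insertion of the diazo carbon into the alkyne C–H bond, which joins the two halves without protecting groups.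

**Diazoketone 16 ⇒ 14 ⇒ 13 ⇒ 12 ⇒ 10 + 11 (10 ⇒ 9).** The diazo group comes from the methyl ketone 14 by diazo transfer. The tetrasubstituted C7=C11 alkene of 14 comes from enol triflate 13 by methyl addition–elimination; no geometry problem arises because both β-substituents are methyl. Triflate 13 comes from dione 12, made by C-alkylation of 11 with bromide 10. The (E)-alkene C4=C5, which later fixes the cis relation of the two ring methyls, is bought with alcohol 9.

**Enyne 8 ⇒ 7 ⇒ 6.** The (E)-silyloxy enyne is the one-carbon homologation product of the vinylogous silyl ester 7, which comes from O-silylation of the malonaldehyde salt 6. The (E) geometry, which later places the C3 oxygen cis to the C4 methyl, is set here by thermodynamics.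

## Alternatives that were turned down

**Alternative 1:** Robinson annulation (the textbook route). Disconnection: C5–C6 (Michael) and C9=C10 (aldol condensation) of ring B. Forward key step: cyclohexanone A1 and a vinyl ketone give octalone A2; then alkylidenation at C7, dehydrogenation to C1=C2, deprotection and esterification. Turned down because A1 must already contain C3 and C4 in defined form, so the key step sets only C5. The cis relation of C14 to C15 depends on Michael addition at the more substituted α-carbon anti to a neighbouring methyl, which is typically only moderately selective. After annulation three further adjustments remain (C7=C11, C1=C2, ester), the dehydrogenation creating a double bond next to the C3 oxygen under oxidising or basic conditions. The count of linear steps would exceed that of the chosen route for a key step that builds one ring and one stereocentre.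

**Alternative 2:** biomimetic 1,2-methyl shift from a eudesmane. Disconnection: the C5–C14 bond, with the methyl returned to C10. Forward key step: ionisation of the tertiary C5 alcohol A3, migration of the C10 methyl to C5 anti to the leaving group, and loss of H9 to give A4 with C9=C10. Turned down because the C5 cation has easier exits (loss of H4 or H6, hydride shift from C4 that scrambles C4). The C10 cation formed after the shift is destabilised by the nearby enone. A3 is itself a four-stereocentre decalin that needs its own annulation route, and A4 still lacks C1=C2. The skeletal change is elegant but buys nothing in step economy.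

**Alternative 3:** dearomative para-alkylation. Disconnection: the C4–C5 bond alone, ring B taken from a phenol. Forward key step: intramolecular SN2 alkylation of phenol A5 at its methyl-bearing para carbon (C5) by the secondary C4 mesylate, closing ring A and giving cyclohexadienone A6. Turned down because the step closes one ring only. It needs substitution at a hindered secondary centre next to a silyloxy carbon in competition with O-alkylation and elimination. The facial outcome at C5 rests on 1,2-induction alone. A6 carries C6=C7 with an isopropyl group, so a contra-conjugative shift of that double bond to the exocyclic C7=C11 position would still be required. A5 needs C3 and C4 set separately beforehand.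

Key step: step 11

Remark: in step 11 whichever catalyst antipode delivers the (aR)-allene is used.

## Route

Step 1
Reactants: 1 (S)-2-methylbutan-1-ol; 2 ethyl (2E)-4-(diethoxyphosphoryl)but-2-enoate
Product: 4 ethyl (2E,4E,6S)-6-methylocta-2,4-dienoate, via (S)-2-methylbutanal 3 (not isolated)
Conditions: 2,2,6,6-tetramethylpiperidin-1-oxyl (TEMPO, 10 mol%), PhI(OAc)2, CH2Cl2, 0 °C to rt; washed and dried solution of 3 added to 2, LiN(SiMe3)2, THF, −78 °C to 0 °C
Reagents that add atoms: none
Why: The oxoammonium oxidation stops at the aldehyde and does not touch the α-stereocentre, and the volatile, epimerisable 3 is used in solution at once. The vinylogous Horner–Wadsworth–Emmons reaction of the lithiated phosphonocrotonate should give the new C4′=C5′ bond with (E) geometry, the C2′=C3′ bond keeping its (E) geometry; C6′ comes unchanged from 1.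

Step 2
Reactants: 4 ethyl (2E,4E,6S)-6-methylocta-2,4-dienoate
Product: 5 (2E,4E,6S)-6-methylocta-2,4-dienoic acid
Conditions: LiOH·H2O, THF/MeOH/H2O, rt; then 1 M HCl
Reagents that add atoms: lithium hydroxide, [Li+].[OH-]
Why: Plain saponification of a dienoate; C6′ is not acidic enough to epimerise under these conditions.

Step 3
Reactants: 6 tetrabutylammonium (1E)-3-oxoprop-1-en-1-olate (malonaldehyde tetrabutylammonium salt)
Product: 7 (2E)-3-[(triisopropylsilyl)oxy]prop-2-enal
Conditions: iPr3SiCl, CH2Cl2, 0 °C to rt
Reagents that add atoms: chlorotriisopropylsilane, CC(C)[Si](Cl)(C(C)C)C(C)C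
Why: O-silylation of the ambident malonaldehyde enolate by the hard silicon electrophile; the extended (E) vinylogous silyl ester is the thermodynamically preferred geometry, and the bulky silyl group is chosen to survive the following base and heat.

Step 4
Reactants: 7 (2E)-3-[(triisopropylsilyl)oxy]prop-2-enal
Product: 8 [(1E)-but-1-en-3-yn-1-yloxy]triisopropylsilane
Conditions: Me3SiCHN2, n-BuLi, THF, −78 °C; then 7, −78 °C to 0 °C
Reagents that add atoms: (trimethylsilyl)diazomethane, C[Si](C)(C)C=[N+]=[N-]
Why: Colvin homologation: 1,2-addition of the lithiated diazomethane, Peterson elimination, loss of N2 and 1,2-hydrogen shift of the alkylidene carbene give the terminal alkyne. The aprotic medium avoids alcoholysis of the vinylogous silyl ester, and the (E) enol ether is not touched.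

Step 5
Reactants: 9 (2E)-2-methylbut-2-en-1-ol
Product: 10 (2E)-1-bromo-2-methylbut-2-ene
Conditions: PBr3 (0.4 equiv), Et2O, −10 °C to 0 °C
Reagents that add atoms: phosphorus tribromide, BrP(Br)Br
Why: SN2 bromination of a primary allylic alcohol at low temperature; the primary bromide with the trisubstituted (E) alkene is also the thermodynamically preferred allylic isomer.

Step 6
Reactants: 10 (2E)-1-bromo-2-methylbut-2-ene; 11 pentane-2,4-dione
Product: 12 3-[(2E)-2-methylbut-2-en-1-yl]pentane-2,4-dione
Conditions: K2CO3, acetone, reflux (11 in excess)
Reagents that add atoms: none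
Why: C-alkylation of the soft dione enolate by a reactive primary allylic bromide (SN2 at CH2, alkene geometry untouched); excess 11 suppresses dialkylation.

Step 7
Reactants: 12 3-[(2E)-2-methylbut-2-en-1-yl]pentane-2,4-dione
Product: 13 3-[(2E)-2-methylbut-2-en-1-yl]-4-oxopent-2-en-2-yl trifluoromethanesulfonate (mixture of enol triflate geometric isomers)
Conditions: (CF3SO2)2O, Et3N, CH2Cl2, −78 °C to 0 °C
Reagents that add atoms: trifluoromethanesulfonic anhydride, O=S(=O)(OS(=O)(=O)C(F)(F)F)C(F)(F)F
Why: O-sulfonylation of the symmetrical dione enolate gives a single constitutional enol triflate; its geometry is irrelevant because both isomers converge in step 8.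

Step 8
Reactants: 13 3-[(2E)-2-methylbut-2-en-1-yl]-4-oxopent-2-en-2-yl trifluoromethanesulfonate
Product: 14 4-methyl-3-[(2E)-2-methylbut-2-en-1-yl]pent-3-en-2-one
Conditions: Me2CuLi (from CuI and MeLi), Et2O/THF, −78 °C to −30 °C
Reagents that add atoms: methyllithium, [Li]C (used as lithium dimethylcuprate, [Li+].C[Cu-]C)
Why: Conjugate addition–elimination of a Gilman cuprate on a β-triflyloxy enone builds the tetrasubstituted C7=C11 alkene. The cuprate does not add to the ketone, and the hindered product enone is a poor acceptor for a second addition.

Step 9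
Reactants: 14 4-methyl-3-[(2E)-2-methylbut-2-en-1-yl]pent-3-en-2-one
Product: 16 1-diazo-4-methyl-3-[(2E)-2-methylbut-2-en-1-yl]pent-3-en-2-one, via trifluoroacetyl ketone 15 (not isolated)
Conditions: LiN(SiMe3)2, THF, −78 °C; CF3CO2CH2CF3; 1 M HCl work-up, crude 15; then CH3SO2N3, Et3N, H2O (1 equiv), MeCN, rt
Reagents that add atoms: methanesulfonyl azide, CS(=O)(=O)N=[N+]=[N-]
Why: Detrifluoroacetylative diazo transfer, the standard entry to α′-diazo enones: kinetic deprotonation at the α′ methyl, Claisen trifluoroacetylation to 15, then diazo transfer with loss of the trifluoroacetyl group as the sulfonamide.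

Step 10
Reactants: 8 [(1E)-but-1-en-3-yn-1-yloxy]triisopropylsilane; 16 1-diazo-4-methyl-3-[(2E)-2-methylbut-2-en-1-yl]pent-3-en-2-one
Product: 17 (1E,9E)-9-methyl-7-(propan-2-ylidene)-1-[(triisopropylsilyl)oxy]undeca-1,9-dien-3-yn-6-one
Conditions: CuI (10 mol%), MeCN, rt, argon, slow addition of 16 to 8 (1.5 equiv); filtration through neutral alumina, used at once
Reagents that add atoms: none
Why: Copper-catalysed coupling of a terminal alkyne with a diazo carbonyl compound: the acetylide of monovalent copper takes up 16 as a carbene, 1,2-migration of the alkynyl group forms C9–C10, and protonation at C9 releases the skipped ynone. Without added base the propargyl tautomer should be retained, so the allene axis stays unformed until step 11.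

Step 11
Reactants: 17 (1E,9E)-9-methyl-7-(propan-2-ylidene)-1-[(triisopropylsilyl)oxy]undeca-1,9-dien-3-yn-6-one
Product: 19 (4aR,5R,6S)-4a,5-dimethyl-3-(propan-2-ylidene)-6-[(triisopropylsilyl)oxy]-4,4a,5,6-tetrahydronaphthalen-2(3H)-one, via (aR)-vinylallenone 18 (not isolated)
Conditions: 1-[3,5-bis(trifluoromethyl)phenyl]-3-[trans-2-(dimethylamino)cyclohexyl]thiourea (10 mol%, the enantiomer that leads to the drawn configuration of 19), toluene, −20 °C, argon; filtration through Florisil; then toluene (0.01 M), 2,6-di-tert-butyl-4-methylphenol (BHT), 90 °C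
Reagents that add atoms: none
Why: Proposed new method: the bifunctional thiourea–tertiary amine deprotonates the doubly activated C9 methylene of 17 (ketone α and propargylic) and its ammonium ion returns the proton to the alkyne terminus C1 inside a hydrogen-bonded ion pair, so that a 1,3-prototropic shift gives the axially chiral vinylallenone 18; the closest known reaction type is the chiral Brønsted base catalysed isomerisation of 3-alkynoates to enantioenriched allenoates, also run in tandem with cycloadditions, which has not been shown for β,γ-alkynyl ketones relayed into an intramolecular Diels–Alder reaction. After removal of the base, 18 reacts as a vinylallene diene (C10=C1–C2=C3) with the tethered unactivated alkene C4=C5 in a thermal type 1 intramolecular [4+2] cycloaddition, the known class of vinylallene Diels–Alder reactions with axial-to-central chirality transfer. Ring A (C1, C2, C3, C4, C5, C10) closes as the six-membered cycloaddition ring through the new bonds C3–C4 and C5–C10, and ring B (C5 to C10) closes through the same C5–C10 bond as the six-membered tether ring; the allene bond C9=C10 that takes no part becomes the enone double bond and C1=C2 is the new ring alkene, so the whole trienone arises without a redox step. Because the substituents on C9 stand perpendicular to the diene plane, the tether C8–C7–C6 can deliver C4=C5 only to the diene face on which C8 lies, so the (aR) axis alone decides the absolute configuration. The same constraint forces C6 exo and therefore both alkene methyls under the diene: C5 (quaternary) and C4 are related by suprafacial addition to the (E)-alkene (methyls cis), and C3 is related to C4 by the (E)-enol ether, whose outside silyloxy group ends up cis to the endo C4 methyl, which gives the all-cis (3S,4R,5R) triad. The step needs high enantioselectivity in the protonation at C1 and no racemisation or Nazarov-type closure of 18; the low isomerisation temperature, the removal of the base before heating and the lack of an sp3 C–H at the diene terminus (no [1,5]-hydrogen shift) are meant to secure this.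

Step 12
Reactants: 19 (4aR,5R,6S)-4a,5-dimethyl-3-(propan-2-ylidene)-6-[(triisopropylsilyl)oxy]-4,4a,5,6-tetrahydronaphthalen-2(3H)-one
Product: 20 (4aR,5R,6S)-6-hydroxy-4a,5-dimethyl-3-(propan-2-ylidene)-4,4a,5,6-tetrahydronaphthalen-2(3H)-one
Conditions: Bu4NF, AcOH, THF, 0 °C to rt
Reagents that add atoms: none
Why: Fluoride cleavage of the Si–O bond leaves the C3–O bond and its configuration untouched; the acetic acid buffer keeps the alkoxide from acting as a base on the dienone.

Step 13
Reactants: 5 (2E,4E,6S)-6-methylocta-2,4-dienoic acid; 20 (4aR,5R,6S)-6-hydroxy-4a,5-dimethyl-3-(propan-2-ylidene)-4,4a,5,6-tetrahydronaphthalen-2(3H)-one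
Product: 22 (1R,2S,8aR)-1,8a-dimethyl-6-oxo-7-(propan-2-ylidene)-1,2,6,7,8,8a-hexahydronaphthalen-2-yl (2E,4E,6S)-6-methylocta-2,4-dienoate, via mixed anhydride 21 (not isolated)
Conditions: 5, 2,4,6-Cl3C6H2COCl, Et3N, toluene, rt; then 20, 4-(dimethylamino)pyridine (DMAP), toluene, rt
Reagents that add atoms: none
Why: Yamaguchi esterification: the hindered aroyl half of 21 directs acyl transfer to the dienoyl carbonyl. The C3–O bond is not broken, so C3 keeps its configuration, and the mild conditions spare the dienoate geometry and the dienone.

## Compound list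

1 | (S)-2-methylbutan-1-ol | CC[C@H](C)CO | starting material
2 | ethyl (2E)-4-(diethoxyphosphoryl)but-2-enoate | CCOC(=O)/C=C/CP(=O)(OCC)OCC | starting material
3 | (S)-2-methylbutanal | CC[C@H](C)C=O | intermediate
4 | ethyl (2E,4E,6S)-6-methylocta-2,4-dienoate | CC[C@H](C)/C=C/C=C/C(=O)OCC | intermediate
5 | (2E,4E,6S)-6-methylocta-2,4-dienoic acid | CC[C@H](C)/C=C/C=C/C(=O)O | intermediate
6 | tetrabutylammonium (1E)-3-oxoprop-1-en-1-olate | [O-]/C=C/C=O.CCCC[N+](CCCC)(CCCC)CCCC | starting material
7 | (2E)-3-[(triisopropylsilyl)oxy]prop-2-enal | O=C/C=C/O[Si](C(C)C)(C(C)C)C(C)C | intermediate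
8 | [(1E)-but-1-en-3-yn-1-yloxy]triisopropylsilane | C#C/C=C/O[Si](C(C)C)(C(C)C)C(C)C | intermediate
9 | (2E)-2-methylbut-2-en-1-ol | C/C=C(\C)CO | starting material
10 | (2E)-1-bromo-2-methylbut-2-ene | C/C=C(\C)CBr | intermediate
11 | pentane-2,4-dione | CC(=O)CC(C)=O | starting material
12 | 3-[(2E)-2-methylbut-2-en-1-yl]pentane-2,4-dione | C/C=C(\C)CC(C(C)=O)C(C)=O | intermediate
13 | 3-[(2E)-2-methylbut-2-en-1-yl]-4-oxopent-2-en-2-yl trifluoromethanesulfonate (enol triflate geometry not defined, mixture) | C/C=C(\C)CC(C(C)=O)=C(C)OS(=O)(=O)C(F)(F)F | intermediate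
14 | 4-methyl-3-[(2E)-2-methylbut-2-en-1-yl]pent-3-en-2-one | C/C=C(\C)CC(=C(C)C)C(C)=O | intermediate
15 | 1,1,1-trifluoro-6-methyl-5-[(2E)-2-methylbut-2-en-1-yl]hept-5-ene-2,4-dione | C/C=C(\C)CC(=C(C)C)C(=O)CC(=O)C(F)(F)F | intermediate
16 | 1-diazo-4-methyl-3-[(2E)-2-methylbut-2-en-1-yl]pent-3-en-2-one | C/C=C(\C)CC(=C(C)C)C(=O)C=[N+]=[N-] | intermediate
17 | (1E,9E)-9-methyl-7-(propan-2-ylidene)-1-[(triisopropylsilyl)oxy]undeca-1,9-dien-3-yn-6-one | C/C=C(\C)CC(=C(C)C)C(=O)CC#C/C=C/O[Si](C(C)C)(C(C)C)C(C)C | intermediate
18 | (aR)-(1E,9E)-9-methyl-7-(propan-2-ylidene)-1-[(triisopropylsilyl)oxy]undeca-1,3,4,9-tetraen-6-one (M helicity of the C3=C4=C5 allene of this chain) | C/C=C(\C)CC(=C(C)C)C(=O)C([H])=[C@]=C([H])/C=C/O[Si](C(C)C)(C(C)C)C(C)C | intermediate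
19 | (4aR,5R,6S)-4a,5-dimethyl-3-(propan-2-ylidene)-6-[(triisopropylsilyl)oxy]-4,4a,5,6-tetrahydronaphthalen-2(3H)-one | CC(C)[Si](O[C@H]1C=CC2=CC(=O)C(=C(C)C)C[C@]2(C)[C@H]1C)(C(C)C)C(C)C | intermediate
20 | (4aR,5R,6S)-6-hydroxy-4a,5-dimethyl-3-(propan-2-ylidene)-4,4a,5,6-tetrahydronaphthalen-2(3H)-one | O[C@H]1C=CC2=CC(=O)C(=C(C)C)C[C@]2(C)[C@H]1C | intermediate
21 | (2E,4E,6S)-6-methylocta-2,4-dienoic 2,4,6-trichlorobenzoic anhydride | CC[C@H](C)/C=C/C=C/C(=O)OC(=O)c1c(Cl)cc(Cl)cc1Cl | intermediate
22 | (1R,2S,8aR)-1,8a-dimethyl-6-oxo-7-(propan-2-ylidene)-1,2,6,7,8,8a-hexahydronaphthalen-2-yl (2E,4E,6S)-6-methylocta-2,4-dienoate | CC[C@H](C)/C=C/C=C/C(=O)O[C@H]1C=CC2=CC(=O)C(=C(C)C)C[C@]2(C)[C@H]1C | target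

## Step count and least certain steps

Total step count: 13. Longest linear sequence: 9 steps (steps 5, 6, 7, 8, 9, 10, 11, 12, 13). The acid branch (steps 1 and 2) and the enyne branch (steps 3 and 4) are two steps each.

**Step 11 (key step, proposed new method).** What may go wrong: insufficient face selection in the proton transfer to C1 that creates the allene axis; loss of axial purity by reversible deprotonation before the cycloaddition; and consumption of the allenone by Nazarov-type closure, amine addition or oligomerisation faster than the cycloaddition onto the hindered trisubstituted alkene.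

Fallback with known chemistry only, setting out from 17: a catalytic amount of Et3N in toluene at rt isomerises 17 to the racemic vinylallenone F1, and heating in toluene gives the racemic silyl ether F2. Its relative configuration is still fixed by the two (E) geometries and the tether. Bu4NF/AcOH gives the racemic alcohol F3. Yamaguchi esterification with 5 through 21 gives 22 together with the diastereomeric ester F4, which differ in the whole core and are separated by preparative chromatography or crystallisation. The fallback returns to the route at 22, at the cost of half of the core.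

**Step 10.** What may go wrong: formation of a free copper carbene from 16 and intramolecular cyclopropanation of the C4=C5 alkene (16 is a 1-diazohex-5-en-2-one, the classical substrate for that reaction) or cyclopropanation of the enol ether; early isomerisation of 17 to racemic allenone; copper-mediated cycloisomerisation of that allenone to a furan.

Fallback without a metal carbene, setting out from 8 and 16: n-BuLi in THF at −78 °C gives the lithium acetylide F5, and one third of an equivalent of BF3·OEt2 gives the trialkynylborane F6. Addition of 16 at −78 °C triggers the Hooz reaction: coordination of the diazo carbon to boron, 1,2-shift of an alkynyl group with loss of N2, and hydrolysis of the boron enolate to 17. The fallback returns at 17; the price is three equivalents of 8 per 16.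

**Step 4.** What may go wrong: attack of the lithiated diazomethane at silicon or at C3 of the vinylogous silyl ester (addition–elimination) instead of 1,2-addition to the aldehyde, and loss of the volatile product on isolation.

Fallback, setting out from 7: Corey–Fuchs homologation. CBr4 and PPh3 in CH2Cl2 at 0 °C give the dibromodiene F7 under neutral conditions. Two equivalents of n-BuLi at −78 °C convert F7 by halogen–lithium exchange and rearrangement into the lithium acetylide F5 (the species of the fallback to step 10), and water gives 8. The fallback returns at 8, or F5 is used directly for F6.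

**Step 13.** What may go wrong: slow acyl transfer to the secondary allylic alcohol shielded by the cis C4 methyl, leaving time for DMAP-induced E/Z drift or deconjugation of the dienoyl donor and for ionisation at the allylic C3–O bond.

Fallback that builds the dienoate on the core, setting out from 20 and 2: one equivalent of LiOH converts 2 into (2E)-4-(diethoxyphosphoryl)but-2-enoic acid F8. Carbodiimide coupling (N,N′-diisopropylcarbodiimide, catalytic DMAP) of the small acid F8 with 20 gives the phosphonate ester F9. Horner–Wadsworth–Emmons reaction of F9 with aldehyde 3 (made from 1 as in step 1) under LiCl/1,8-diazabicyclo[5.4.0]undec-7-ene gives 22, where the fallback returns to the route.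

## Further compounds

F1 | step 11 | racemic (1E,9E)-9-methyl-7-(propan-2-ylidene)-1-[(triisopropylsilyl)oxy]undeca-1,3,4,9-tetraen-6-one | C/C=C(\C)CC(=C(C)C)C(=O)C([H])=[C@]=C([H])/C=C/O[Si](C(C)C)(C(C)C)C(C)C.C/C=C(\C)CC(=C(C)C)C(=O)C([H])=[C@@]=C([H])/C=C/O[Si](C(C)C)(C(C)C)C(C)C
F2 | step 11 | racemic (4aR,5R,6S)-4a,5-dimethyl-3-(propan-2-ylidene)-6-[(triisopropylsilyl)oxy]-4,4a,5,6-tetrahydronaphthalen-2(3H)-one (with its enantiomer) | CC(C)[Si](O[C@H]1C=CC2=CC(=O)C(=C(C)C)C[C@]2(C)[C@H]1C)(C(C)C)C(C)C.CC(C)[Si](O[C@@H]1C=CC2=CC(=O)C(=C(C)C)C[C@@]2(C)[C@@H]1C)(C(C)C)C(C)C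
F3 | step 11 | racemic (4aR,5R,6S)-6-hydroxy-4a,5-dimethyl-3-(propan-2-ylidene)-4,4a,5,6-tetrahydronaphthalen-2(3H)-one (with its enantiomer) | O[C@H]1C=CC2=CC(=O)C(=C(C)C)C[C@]2(C)[C@H]1C.O[C@@H]1C=CC2=CC(=O)C(=C(C)C)C[C@@]2(C)[C@@H]1C
F4 | step 11 | (1S,2R,8aS)-1,8a-dimethyl-6-oxo-7-(propan-2-ylidene)-1,2,6,7,8,8a-hexahydronaphthalen-2-yl (2E,4E,6S)-6-methylocta-2,4-dienoate | CC[C@H](C)/C=C/C=C/C(=O)O[C@@H]1C=CC2=CC(=O)C(=C(C)C)C[C@@]2(C)[C@@H]1C
F5 | step 10 | lithium (3E)-4-[(triisopropylsilyl)oxy]but-3-en-1-yn-1-ide | [Li]C#C/C=C/O[Si](C(C)C)(C(C)C)C(C)C
F6 | step 10 | tris{(3E)-4-[(triisopropylsilyl)oxy]but-3-en-1-yn-1-yl}borane | B(C#C/C=C/O[Si](C(C)C)(C(C)C)C(C)C)(C#C/C=C/O[Si](C(C)C)(C(C)C)C(C)C)C#C/C=C/O[Si](C(C)C)(C(C)C)C(C)C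
F7 | step 4 | {[(1E)-4,4-dibromobuta-1,3-dien-1-yl]oxy}triisopropylsilane | BrC(Br)=C/C=C/O[Si](C(C)C)(C(C)C)C(C)C
F8 | step 13 | (2E)-4-(diethoxyphosphoryl)but-2-enoic acid | OC(=O)/C=C/CP(=O)(OCC)OCC
F9 | step 13 | (1R,2S,8aR)-1,8a-dimethyl-6-oxo-7-(propan-2-ylidene)-1,2,6,7,8,8a-hexahydronaphthalen-2-yl (2E)-4-(diethoxyphosphoryl)but-2-enoate | CCOP(=O)(OCC)C/C=C/C(=O)O[C@H]1C=CC2=CC(=O)C(=C(C)C)C[C@]2(C)[C@H]1C
A1 | alternative 1 | (3R,4S)-4-[(tert-butyldimethylsilyl)oxy]-2,3-dimethylcyclohexan-1-one (C2 epimerisable) | CC(C)(C)[Si](C)(C)O[C@H]1CCC(=O)C(C)[C@H]1C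
A2 | alternative 1 | (4aR,5R,6S)-6-[(tert-butyldimethylsilyl)oxy]-4a,5-dimethyl-4,4a,5,6,7,8-hexahydronaphthalen-2(3H)-one | CC(C)(C)[Si](C)(C)O[C@H]1CCC2=CC(=O)CC[C@]2(C)[C@H]1C
A3 | alternative 2 | (4aR,5S,6S,8aR)-6-[(tert-butyldimethylsilyl)oxy]-4a-hydroxy-5,8a-dimethyl-3-(propan-2-ylidene)octahydronaphthalen-2(1H)-one | CC(C)(C)[Si](C)(C)O[C@H]1CC[C@]2(C)CC(=O)C(=C(C)C)C[C@@]2(O)[C@H]1C
A4 | alternative 2 | (4aR,5R,6S)-6-[(tert-butyldimethylsilyl)oxy]-4a,5-dimethyl-3-(propan-2-ylidene)-4,4a,5,6,7,8-hexahydronaphthalen-2(3H)-one | CC(C)(C)[Si](C)(C)O[C@H]1CCC2=CC(=O)C(=C(C)C)C[C@]2(C)[C@H]1C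
A5 | alternative 3 | (2R,3S,4Z)-3-[(tert-butyldimethylsilyl)oxy]-5-[5-hydroxy-2-methyl-4-(propan-2-yl)phenyl]pent-4-en-2-yl methanesulfonate | CC(C)c1cc(C)c(/C=C\[C@H](O[Si](C)(C)C(C)(C)C)[C@@H](C)OS(C)(=O)=O)cc1O
A6 | alternative 3 | (4aR,5R,6S)-6-[(tert-butyldimethylsilyl)oxy]-4a,5-dimethyl-3-(propan-2-yl)-5,6-dihydronaphthalen-2(4aH)-one | CC(C)(C)[Si](C)(C)O[C@H]1C=CC2=CC(=O)C(C(C)C)=C[C@]2(C)[C@H]1C
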